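Ring A is disconnected by a retro-[4+2]: the C3(O)–C4(CH3) pair is an (E)-propanal silyl enol ether, and C2–C1–C10–C5 is a vinyl dienone whose C9 ketone (the later enol carbon of ring B) polarises C5. The diene is 4-vinylcar-3-en-5-one from (+)-3-carene; its gem-dimethylcyclopropane (C7, C8, C11) shields one face and is the latent isopropylidene. One Lewis-acid inverse-electron-demand Diels–Alder step closes ring A and sets C3, C4 and C5. Acylation, acid opening of the cyclopropane and C8 hydroxylation with tautomerisation to the diosphenol finish the synthesis. Eremophilane numbering is used throughout.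

Key step: step 5

Remark: (+)-3-carene is taken as the commercial (1S,6R) enantiomer; locants refer to the target (C3 acyloxy carbon, C4 secondary-methyl carbon, C5 quaternary carbon, C7=C11 isopropylidene, C8 ketone, C9 enol carbon, C10 sp2 ring-fusion carbon); compound 17 is a mixture of C8 epimers of no consequence.

Step 1
Reactants: 1 (+)-3-carene
Product: 2 car-3-en-5-one, (1R,6S)-4,7,7-trimethylbicyclo[4.1.0]hept-3-en-2-one
Conditions: t-BuOOH (3 equiv), Cr(CO)6 (0.3 equiv), MeCN, reflux
Reagents that add atoms: tert-butyl hydroperoxide, CC(C)(C)OO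
Why: Chromium-catalysed allylic oxidation should convert the allylic, cyclopropylcarbinyl methylene next to the unsubstituted alkene carbon into the ketone in preference to the methylene flanked by the methyl-bearing carbon, and the two cyclopropane stereocentres of 1 are not touched.

Step 2
Reactants: 2 car-3-en-5-one
Product: 3 (1R,6S)-3-iodo-4,7,7-trimethylbicyclo[4.1.0]hept-3-en-2-one
Conditions: I2 (0.6 equiv), PhI(OCOCF3)2 (0.6 equiv), pyridine (2 equiv), CH2Cl2, rt
Reagents that add atoms: iodine, II
Why: Electrophilic alpha-iodination of the enone (iodine activated by the hypervalent iodine reagent, pyridine as base) should give the alpha-iodoenone needed for cross-coupling, and no stereocentre is formed or touched.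

Step 3
Reactants: 3 the alpha-iodoenone
Product: 4 (1R,6S)-3-ethenyl-4,7,7-trimethylbicyclo[4.1.0]hept-3-en-2-one (4-vinylcar-3-en-5-one)
Conditions: tributyl(vinyl)stannane (1.2 equiv), PdCl2(PhCN)2 (5 mol%), AsPh3 (10 mol%), CuI (10 mol%), NMP, rt
Reagents that add atoms: tributyl(vinyl)stannane, C=C[Sn](CCCC)(CCCC)CCCC
Why: Stille coupling of the alpha-iodoenone under ligand-accelerated, copper-assisted conditions at room temperature should install C1 and C2 as the vinyl group and complete the cross-conjugated diene, and no stereocentre is formed.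

Step 4
Reactants: 5 allyloxy(tert-butyl)dimethylsilane
Product: 6 (E)-tert-butyldimethyl(prop-1-en-1-yloxy)silane
Conditions: [Ir(cod)(PMePh2)2]PF6 (1 mol%, pre-activated with H2), THF, rt
Reagents that add atoms: none
Why: Iridium-hydride-catalysed allyl ether to enol ether isomerisation should give the (E)-propenyl silyl ether selectively, which fixes the alkene geometry that later becomes the trans relation of the C3 oxygen and the C4 methyl.

Step 5
Reactants: 4 the vinyl dienone; 6 the (E)-silyl enol ether
Product: 7 (3R,4R,5R,7S,8R)-3-(tert-butyldimethylsilyloxy)-8,11-cycloeremophil-1(10)-en-9-one (cyclopropane C7–C8–C11 on the face opposite to the new C4–C5 bond; C4 and C5 methyls cis; C3 oxygen trans to the C4 methyl)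
Conditions: 6 (2.5 equiv), EtAlCl2 (0.3 equiv), CH2Cl2, −78 to −40 °C
Reagents that add atoms: none
Why: The step is a Lewis-acid-promoted inverse-electron-demand Diels–Alder reaction in which the aluminium-complexed 2-vinyl enone acts as a 2-acyl diene (C5=C10–C1=C2) and 6 as the electron-rich dienophile, concerted but strongly asynchronous with the C4–C5 bond leading, so that the nucleophilic beta-carbon of the enol ether meets the electrophilic beta-carbon C5 and the regiochemistry is fixed. The closest known reaction types are the vinylquinone Diels–Alder reaction and Lewis-acid cycloadditions of 2-carbonyl-1,3-dienes with enol ethers. Ring A closes as an intermolecular [4+2] that forms the C4–C5 and C2–C3 sigma bonds and leaves the C1=C10 alkene. C5 is set by facial control, because the endo methyl of the gem-dimethylcyclopropane covers one face and the dienophile adds anti to the cyclopropane. C4 and C3 are set by the (E) geometry of 6 together with the exo placement of the C4 methyl, which avoids the underside of ring B, puts the silyloxy group endo, and makes the C4 methyl cis to the C5 methyl and trans to the C3 oxygen. The step needs carbon closure at C2 in preference to oxygen or C10 closure, which aluminium on the carbonyl oxygen and the strain-free six-membered ring should secure.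

Step 6
Reactants: 7 the silyl ether adduct
Product: 8 (3R,4R,5R,7S,8R)-3-hydroxy-8,11-cycloeremophil-1(10)-en-9-one
Conditions: HF·pyridine, pyridine, THF, 0 °C to rt
Reagents that add atoms: none
Why: Fluoride-mediated desilylation under mildly acidic conditions should free the C3 alcohol without epimerisation and without a base that could trigger elimination from the gamma-position of the enone.

Step 7
Reactants: 9 4-methylfuran-2(5H)-one
Product: 10 (Z)-4-chloro-3-methylbut-2-enoyl chloride
Conditions: SOCl2 (1.5 equiv), ZnCl2 (5 mol%), neat, 70 °C; distillation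
Reagents that add atoms: thionyl chloride, O=S(Cl)Cl
Why: Lewis-acid-catalysed ring opening of the lactone by thionyl chloride (the gamma-butyrolactone to 4-chlorobutanoyl chloride reaction) should cleave the allylic C–O bond and give the chloro acid chloride with the Z geometry inherited from the ring.

Step 8
Reactants: 8 the C3 alcohol; 10 the chloro acid chloride
Product: 11 (3R,4R,5R,7S,8R)-3-[(Z)-4-chloro-3-methylbut-2-enoyloxy]-8,11-cycloeremophil-1(10)-en-9-one
Conditions: 10 (1.3 equiv), pyridine (3 equiv), CH2Cl2, 0 °C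
Reagents that add atoms: none
Why: Acylation of the secondary alcohol by the acid chloride with pyridine as the only base (to avoid vinylketene formation and E/Z scrambling) should give the ester with retention at C3, because the C–O bond of the alcohol is not broken.

Step 9
Reactants: 11 the allylic chloride ester; 12 angelic acid, (Z)-2-methylbut-2-enoic acid
Product: 14 (3R,4R,5R,7S,8R)-3-{(Z)-4-[(Z)-2-methylbut-2-enoyloxy]-3-methylbut-2-enoyloxy}-8,11-cycloeremophil-1(10)-en-9-one, via potassium angelate 13 (not isolated)
Conditions: 12 (1.5 equiv), KHCO3 (1.5 equiv), DMF, rt; then 11, NaI (0.1 equiv), rt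
Reagents that add atoms: none
Why: SN2 displacement of the allylic chloride by the carboxylate (iodide-catalysed, Finkelstein-assisted O-alkylation) should form the angelate ester without ever activating angelic acid, so its Z geometry cannot drift to the tiglate, and no stereocentre is affected.

Step 10
Reactants: 14 the cyclopropyl enone diester
Product: 15 (3R,4R,5R)-3-{(Z)-4-[(Z)-2-methylbut-2-enoyloxy]-3-methylbut-2-enoyloxy}eremophila-1(10),7(11)-dien-9-one
Conditions: p-TsOH·H2O (0.2 equiv), CH2Cl2, 0 °C to rt, stopped at full conversion of 14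
Reagents that add atoms: none
Why: Acid-catalysed ring opening of the conjugated cyclopropyl ketone (protonation at oxygen, cleavage of the external C8–C11 bond to the tertiary C11 cation, loss of the C7 proton to the conjugated dienol, kinetic protonation at C8) should give the beta,gamma-unsaturated ketone with the C7=C11 alkene, erasing the auxiliary stereocentres C7 and C8 while C3, C4 and C5 are untouched.

Step 11
Reactants: 15 the beta,gamma-unsaturated ketone
Product: 18 (3R,4R,5R)-3-{(Z)-4-[(Z)-2-methylbut-2-enoyloxy]-3-methylbut-2-enoyloxy}-9-hydroxyeremophila-7(11),9-dien-8-one (target), via potassium dienolate 16 (not isolated), via C8 acyloin 17 (not isolated)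
Conditions: KN(SiMe3)2 (1.05 equiv), THF, −78 °C; 2-(phenylsulfonyl)-3-phenyloxaziridine (1.3 equiv), −78 °C; AcOH; then DBU (0.2 equiv), CH2Cl2, rt
Reagents that add atoms: 2-(phenylsulfonyl)-3-phenyloxaziridine, O=S(=O)(c1ccccc1)N1OC1c1ccccc1
Why: Kinetic deprotonation of the doubly activated C8 methylene and alpha-selective oxygen transfer from the N-sulfonyloxaziridine (enolate hydroxylation) should give the acyloin, which base-catalysed enediol tautomerisation with protonation at C1 converts into the conjugated, hydrogen-bonded diosphenol as the thermodynamic sink, the transient C8 stereocentre being lost when C8 becomes the ketone carbon.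

Compound list
1 | (+)-3-carene, (1S,6R)-3,7,7-trimethylbicyclo[4.1.0]hept-3-ene | CC1=CC[C@@H]2[C@H](C1)C2(C)C | starting material
2 | car-3-en-5-one, (1R,6S)-4,7,7-trimethylbicyclo[4.1.0]hept-3-en-2-one | CC1=CC(=O)[C@@H]2[C@H](C1)C2(C)C | intermediate
3 | (1R,6S)-3-iodo-4,7,7-trimethylbicyclo[4.1.0]hept-3-en-2-one | CC1=C(I)C(=O)[C@@H]2[C@H](C1)C2(C)C | intermediate
4 | (1R,6S)-3-ethenyl-4,7,7-trimethylbicyclo[4.1.0]hept-3-en-2-one | CC1=C(C=C)C(=O)[C@@H]2[C@H](C1)C2(C)C | intermediate
5 | allyloxy(tert-butyl)dimethylsilane | C=CCO[Si](C)(C)C(C)(C)C | starting material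
6 | (E)-tert-butyldimethyl(prop-1-en-1-yloxy)silane | C/C=C/O[Si](C)(C)C(C)(C)C | intermediate
7 | (3R,4R,5R,7S,8R)-3-(tert-butyldimethylsilyloxy)-8,11-cycloeremophil-1(10)-en-9-one | CC(C)(C)[Si](C)(C)O[C@@H]1CC=C2C(=O)[C@@H]3[C@H](C[C@]2(C)[C@H]1C)C3(C)C | intermediate
8 | (3R,4R,5R,7S,8R)-3-hydroxy-8,11-cycloeremophil-1(10)-en-9-one | O[C@@H]1CC=C2C(=O)[C@@H]3[C@H](C[C@]2(C)[C@H]1C)C3(C)C | intermediate
9 | 4-methylfuran-2(5H)-one | CC1=CC(=O)OC1 | starting material
10 | (Z)-4-chloro-3-methylbut-2-enoyl chloride | ClC/C(C)=C\C(Cl)=O | intermediate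
11 | (3R,4R,5R,7S,8R)-3-[(Z)-4-chloro-3-methylbut-2-enoyloxy]-8,11-cycloeremophil-1(10)-en-9-one | ClC/C(C)=C\C(=O)O[C@@H]1CC=C2C(=O)[C@@H]3[C@H](C[C@]2(C)[C@H]1C)C3(C)C | intermediate
12 | angelic acid, (Z)-2-methylbut-2-enoic acid | C/C=C(/C)C(O)=O | starting material
13 | potassium angelate (not isolated) | C/C=C(/C)C([O-])=O.[K+] | intermediate
14 | (3R,4R,5R,7S,8R)-3-{(Z)-4-[(Z)-2-methylbut-2-enoyloxy]-3-methylbut-2-enoyloxy}-8,11-cycloeremophil-1(10)-en-9-one | C/C=C(/C)C(=O)OC/C(C)=C\C(=O)O[C@@H]1CC=C2C(=O)[C@@H]3[C@H](C[C@]2(C)[C@H]1C)C3(C)C | intermediate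
15 | (3R,4R,5R)-3-{(Z)-4-[(Z)-2-methylbut-2-enoyloxy]-3-methylbut-2-enoyloxy}eremophila-1(10),7(11)-dien-9-one | C/C=C(/C)C(=O)OC/C(C)=C\C(=O)O[C@@H]1CC=C2C(=O)CC(=C(C)C)C[C@]2(C)[C@H]1C | intermediate
16 | potassium eremophila-1(10),7(11),8-trien-9-olate of 15 (not isolated) | C/C=C(/C)C(=O)OC/C(C)=C\C(=O)O[C@@H]1CC=C2C([O-])=CC(=C(C)C)C[C@]2(C)[C@H]1C.[K+] | intermediate
17 | (3R,4R,5R)-8-hydroxy-3-{(Z)-4-[(Z)-2-methylbut-2-enoyloxy]-3-methylbut-2-enoyloxy}eremophila-1(10),7(11)-dien-9-one, C8 epimers (not isolated) | C/C=C(/C)C(=O)OC/C(C)=C\C(=O)O[C@@H]1CC=C2C(=O)C(O)C(=C(C)C)C[C@]2(C)[C@H]1C | intermediate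
18 | (3R,4R,5R)-3-{(Z)-4-[(Z)-2-methylbut-2-enoyloxy]-3-methylbut-2-enoyloxy}-9-hydroxyeremophila-7(11),9-dien-8-one | C/C=C(/C)C(=O)OC/C(C)=C\C(=O)O[C@@H]1CCC2=C(O)C(=O)C(=C(C)C)C[C@]2(C)[C@H]1C | target

Total step count: 11. Longest linear sequence: 9 steps (steps 1, 2, 3, 5, 6, 8, 9, 10, 11, from (+)-3-carene).

Steps most likely to fail

Step 5 (key step). The cycloaddition may close through the carbonyl oxygen or through C10 (dihydropyran or cyclobutane formation). Silyl transfer may stop it at a simple Michael adduct. The exo preference of the C4 methyl may erode, or the reaction may stall because the C5 methyl sits on the inside of the s-cis diene. The fallback is a Lewis-acid-free, pressure-driven cycloaddition with an alkyl enol ether and sets out from 4. 4-Methoxybenzyl alcohol is allylated (NaH, allyl bromide, THF) to allyl 4-methoxybenzyl ether F1. The same iridium catalyst isomerises it to (E)-1-methoxy-4-[(prop-1-en-1-yloxy)methyl]benzene F2. F2 and 4 at 12 kbar in CH2Cl2 (or with Eu(fod)3 at 60 °C) should give the 4-methoxybenzyl ether adduct F3. Oxidative cleavage with DDQ in wet CH2Cl2 comes back to the route at 8.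

Step 10. The C11 cation may lose a methyl proton instead of the C7 proton, the new alkene may migrate further into conjugation with the ketone, or the acid may cause Z to E drift in the two enoate units. The fallback sets out from 14 and avoids the free cation. HCl in Et2O at 0 °C should add across the cyclopropane to give the tertiary chloride F4. Soft enolisation (Me3SiOTf, Et3N, CH2Cl2, −78 °C) gives the cross-conjugated trimethylsilyl enol ether F5. Rubottom oxidation (mCPBA, NaHCO3, then citric acid in MeOH) gives the 8-hydroxy-11-chloro ketone F6. DBU in CH2Cl2 then effects enediol tautomerisation and E1cB loss of HCl across C7–C11, and comes back to the route at 18.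

Step 11. The base may deprotonate C2, with elimination of the C3 acyloxy group, or the gamma-positions of the side chain, or oxygen may be delivered to C11 instead of C8. The fallback sets out from 15 and uses no strong base. Mn(OAc)3·2H2O in benzene at reflux (alpha'-acetoxylation of the enone through the manganese enolate) should give the 8-acetoxy ketone F7. Brief methanolysis of this activated acetate (K2CO3, 0.1 equiv, MeOH, −10 °C) releases the acyloin and comes back to the route at 17, which tautomerises to 18 under the same conditions.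

Further compounds
F1 | step 5 | allyl 4-methoxybenzyl ether | C=CCOCc1ccc(OC)cc1
F2 | step 5 | (E)-1-methoxy-4-[(prop-1-en-1-yloxy)methyl]benzene | C/C=C/OCc1ccc(OC)cc1
F3 | step 5 | (3R,4R,5R,7S,8R)-3-(4-methoxybenzyloxy)-8,11-cycloeremophil-1(10)-en-9-one | COc1ccc(CO[C@@H]2CC=C3C(=O)[C@@H]4[C@H](C[C@]3(C)[C@H]2C)C4(C)C)cc1
F4 | step 10 | (3R,4R,5R,7S)-11-chloro-3-{(Z)-4-[(Z)-2-methylbut-2-enoyloxy]-3-methylbut-2-enoyloxy}eremophil-1(10)-en-9-one | C/C=C(/C)C(=O)OC/C(C)=C\C(=O)O[C@@H]1CC=C2C(=O)C[C@H](C[C@]2(C)[C@H]1C)C(C)(C)Cl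
F5 | step 10 | (3R,4R,5R,7S)-11-chloro-9-(trimethylsilyloxy)eremophila-1(10),8-dien-3-yl (Z)-4-[(Z)-2-methylbut-2-enoyloxy]-3-methylbut-2-enoate | C/C=C(/C)C(=O)OC/C(C)=C\C(=O)O[C@@H]1CC=C2C(O[Si](C)(C)C)=C[C@H](C[C@]2(C)[C@H]1C)C(C)(C)Cl
F6 | step 10 | (3R,4R,5R,7S)-11-chloro-8-hydroxy-3-{(Z)-4-[(Z)-2-methylbut-2-enoyloxy]-3-methylbut-2-enoyloxy}eremophil-1(10)-en-9-one, C8 epimers | C/C=C(/C)C(=O)OC/C(C)=C\C(=O)O[C@@H]1CC=C2C(=O)C(O)[C@H](C[C@]2(C)[C@H]1C)C(C)(C)Cl
F7 | step 11 | (3R,4R,5R)-8-acetoxy-3-{(Z)-4-[(Z)-2-methylbut-2-enoyloxy]-3-methylbut-2-enoyloxy}eremophila-1(10),7(11)-dien-9-one, C8 epimers | C/C=C(/C)C(=O)OC/C(C)=C\C(=O)O[C@@H]1CC=C2C(=O)C(OC(C)=O)C(=C(C)C)C[C@]2(C)[C@H]1C
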